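**Retrosynthetic overview**
1. Numbering (tricyclo[5.3.1.0(1,5)]undecane): ring A = C1, C7, C8, C9, C10, C11 (enolised cyclohexanetrione, acyl group on C9); ring B = C1, C5, C6, C7, C11; ring C = C1, C2, C3, C4, C5 (the cyclopentane).
2. The C(CH3)2OH group on C3 is cut back to a methyl ketone (MeMgBr), and the ketone to a but-2-ynyl group on C1, an alkyne at ketone oxidation level.
3. Key disconnections, made in one flask: C3–C4 (tertiary C4 cation plus alkyne, closes ring C last) and C1–C5 (radical 5-exo, closes ring B); what is left is ring A alone, a dearomatised acylphloroglucinol.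
4. Enabling feature: C1 lies between the C10 and C11 carbonyls of ring A (an easily formed enol radical) and 1,3 to the quaternary C7, whose prenyl group supplies C6, C5 and the CMe2 carbon C4; the chain on C1 supplies C2 and the alkyne carbon C3.
5. Ring order A (aromatic, then dearomatised by palladium-catalysed enantioselective prenylation, which sets C7) → B → C; C1 and C5 follow from C7 through the bicycle, and C3 is set by ketonisation, not by C–C bond formation.

Key step: step 4

Remark: the enolised triketones are drawn as one tautomer each, and the stereodescriptors refer to the tautomer drawn.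

**Step 1**
Reactants: 1 2-methylbenzene-1,3,5-triol; 2 2-methylpropanoyl chloride
Product: 3 1-(2,4,6-trihydroxy-3-methylphenyl)-2-methylpropan-1-one
Conditions: AlCl3, PhNO2/CH2Cl2, 0 to 60 °C; aq. HCl
Reagents that add atoms: 2-methylpropanoyl chloride (2), CC(C)C(Cl)=O
Why: Friedel–Crafts C-acylation of the electron-rich triol at one of its two equivalent free ring positions; the first acyl group deactivates the ring against a second, and no stereocentre is formed.

**Step 2**
Reactants: 3 1-(2,4,6-trihydroxy-3-methylphenyl)-2-methylpropan-1-one; 4 1-bromobut-2-yne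
Product: 5 1-[3-(but-2-yn-1-yl)-2,4,6-trihydroxy-5-methylphenyl]-2-methylpropan-1-one
Conditions: KOH, H2O, 0 °C; aq. HCl
Reagents that add atoms: 1-bromobut-2-yne (4), CC#CCBr
Why: SN2 C-alkylation of the ambident phenolate at the only unsubstituted ring carbon, favoured over O-alkylation in water where the oxygen atoms are hydrogen-bonded; no stereocentre is formed.

**Step 3**
Reactants: 5 1-[3-(but-2-yn-1-yl)-2,4,6-trihydroxy-5-methylphenyl]-2-methylpropan-1-one; 6 3-methylbut-2-en-1-yl acetate
Product: 7 (4R)-6-(but-2-yn-1-yl)-3,5-dihydroxy-4-methyl-4-(3-methylbut-2-en-1-yl)-2-(2-methylpropanoyl)cyclohexa-2,5-dien-1-one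
Conditions: Pd2(dba)3·CHCl3 (cat.), DACH-phenyl Trost ligand (cat., as the single enantiomer that gives 7), Et3N, THF, 0 °C
Reagents that add atoms: 3-methylbut-2-en-1-yl acetate (6), CC(C)=CCOC(C)=O
Why: Tsuji–Trost asymmetric allylic alkylation run as an alkylative dearomatisation, in which the prenyl–palladium cation is attacked at its unsubstituted terminus by the methyl-bearing ring carbon (the less hindered of the two fully substituted nucleophilic carbons) and the chiral ligand pocket selects the face of the phenolate, so that the quaternary centre should form as R (the ligand enantiomer that leads to this sense is assigned by a test reaction).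

**Step 4**
Reactants: 7 (4R)-6-(but-2-yn-1-yl)-3,5-dihydroxy-4-methyl-4-(3-methylbut-2-en-1-yl)-2-(2-methylpropanoyl)cyclohexa-2,5-dien-1-one
Product: 10 (1S,3S,5S,7S)-3-acetyl-8-hydroxy-4,4,7-trimethyl-9-(2-methylpropanoyl)tricyclo[5.3.1.0(1,5)]undec-8-ene-10,11-dione, via bicyclic isopropenyl alkyne 8 (not isolated), via tricyclic enol trifluoroacetate 9 (not isolated)
Conditions: Mn(OAc)3·2H2O, Cu(OAc)2·H2O, AcOH, 25 °C; evaporate; CF3CO2H, CH2Cl2, 0 °C; then THF/H2O, NaOAc/AcOH buffer (pH 4.5), 0 °C
Reagents that add atoms: trifluoroacetic acid, OC(=O)C(F)(F)F (its oxygen becomes the ketone oxygen); water, O (cleaves the trifluoroacetyl group of 9)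
Why: Proposed new method: Mn(OAc)3 oxidises the enolised triketone of 7 by one electron to a radical with spin on C1, which adds 5-exo-trig to the prenyl alkene on C7 and closes ring B, and Cu(OAc)2 intercepts the new tertiary C4 radical by oxidative elimination to the isopropenyl compound 8 before it can add to the alkyne; this half is the known manganese/copper oxidative radical cyclisation of dearomatised acylphloroglucinols. CF3CO2H then protonates 8 at the terminal alkene carbon, the tertiary C4 cation is attacked 5-exo-dig by the inner alkyne carbon C3 so that ring C closes last, and the linear vinyl cation is held as enol trifluoroacetate 9; this half follows the alkyne-terminated cationic cyclisations that give cyclopentyl methyl ketones, and what is new is their coupling to the radical closure in one flask on a bridged triketone. C1 is set relative to C7 because the one-carbon tether C6 can reach only one face of the planar C1 radical, and C5 is set because the CMe2 terminus turns exo, away from the three-carbon bridge, the only orientation from which C4 can later reach the alkyne. C3 is deliberately not made in a carbon–carbon bond-forming event: buffered hydrolysis of 9 releases the exocyclic enol, and the acidic enol OH on C10 lies under C3 and should deliver its proton through a six-membered transition state to the face syn to C10, which leaves the acetyl group syn to the C11 bridge as in the target. The step needs closure through C1 and not through the acyl-bearing C9, which the higher spin density and lower hindrance at C1 secure, and capture of both cations by carbon and not by oxygen, which is secured because C4 stands exo and remote from the enol oxygens on C8 and C10 and because oxygen capture of the vinyl cation would create a bridgehead alkene. Because C3 is α to the new ketone, a wrong epimer can be re-enolised and returned.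

**Step 5**
Reactants: 10 (1S,3S,5S,7S)-3-acetyl-8-hydroxy-4,4,7-trimethyl-9-(2-methylpropanoyl)tricyclo[5.3.1.0(1,5)]undec-8-ene-10,11-dione
Product: 11 (1S,3S,5S,7S)-8-hydroxy-3-(2-hydroxypropan-2-yl)-4,4,7-trimethyl-9-(2-methylpropanoyl)tricyclo[5.3.1.0(1,5)]undec-8-ene-10,11-dione
Conditions: MeMgBr (excess), CeCl3, THF, −78 °C; aq. NH4Cl
Reagents that add atoms: methylmagnesium bromide, C[Mg]Br
Why: Cerium-mediated Grignard 1,2-addition to the only accessible ketone, since the first equivalent turns the triketone into an unreactive enolate and the C11 ketone is flanked by two quaternary carbons, while the weakly basic cerium reagent should not enolise C3; no new stereocentre is formed.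

**Compound list**
1 | 2-methylbenzene-1,3,5-triol | Cc1c(O)cc(O)cc1O | starting material
2 | 2-methylpropanoyl chloride | CC(C)C(Cl)=O | starting material
3 | 1-(2,4,6-trihydroxy-3-methylphenyl)-2-methylpropan-1-one | CC(C)C(=O)c1c(O)cc(O)c(C)c1O | intermediate
4 | 1-bromobut-2-yne | CC#CCBr | starting material
5 | 1-[3-(but-2-yn-1-yl)-2,4,6-trihydroxy-5-methylphenyl]-2-methylpropan-1-one | CC#CCc1c(O)c(C)c(O)c(C(=O)C(C)C)c1O | intermediate
6 | 3-methylbut-2-en-1-yl acetate | CC(C)=CCOC(C)=O | starting material
7 | (4R)-6-(but-2-yn-1-yl)-3,5-dihydroxy-4-methyl-4-(3-methylbut-2-en-1-yl)-2-(2-methylpropanoyl)cyclohexa-2,5-dien-1-one | CC#CCC1=C(O)[C@@](C)(CC=C(C)C)C(O)=C(C(=O)C(C)C)C1=O | intermediate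
8 | (1S,5S,7S)-1-(but-2-yn-1-yl)-4-hydroxy-5-methyl-3-(2-methylpropanoyl)-7-(prop-1-en-2-yl)bicyclo[3.2.1]oct-3-ene-2,8-dione (isopropenyl exo, syn to C8) | CC(C)C(=O)C1=C(O)[C@]2(C)C[C@@H](C(C)=C)[C@](CC#CC)(C1=O)C2=O | intermediate
9 | 1-[(1S,5S,7S)-8-hydroxy-4,4,7-trimethyl-9-(2-methylpropanoyl)-10,11-dioxotricyclo[5.3.1.0(1,5)]undec-8-en-3-ylidene]ethyl trifluoroacetate (E/Z mixture, both isomers give 10) | CC(C)C(=O)C1=C(O)[C@]2(C)C[C@H]3C(C)(C)C(=C(C)OC(=O)C(F)(F)F)C[C@@]3(C1=O)C2=O | intermediate
10 | (1S,3S,5S,7S)-3-acetyl-8-hydroxy-4,4,7-trimethyl-9-(2-methylpropanoyl)tricyclo[5.3.1.0(1,5)]undec-8-ene-10,11-dione | CC(C)C(=O)C1=C(O)[C@]2(C)C[C@H]3C(C)(C)[C@@H](C(C)=O)C[C@@]3(C1=O)C2=O | intermediate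
11 | (1S,3S,5S,7S)-8-hydroxy-3-(2-hydroxypropan-2-yl)-4,4,7-trimethyl-9-(2-methylpropanoyl)tricyclo[5.3.1.0(1,5)]undec-8-ene-10,11-dione | CC(C)C(=O)C1=C(O)[C@]2(C)C[C@H]3C(C)(C)[C@@H](C(C)(C)O)C[C@@]3(C1=O)C2=O | target

**Total step count:** 5. **Longest linear sequence:** 5 steps (1 → 3 → 5 → 7 → 10 → 11).

**Three steps most likely to fail**

Step 4 (proposed new method). What may go wrong: the tertiary radical may add to the alkyne before copper oxidises it, the cationic closure may stall at the stage of 8, or facial control at C3 may be lost through acid-catalysed enolisation during hydrolysis. The fallback uses known chemistry, with a prenyl group in place of the alkyne as terminator and the tertiary alcohol made by alkene hydration. It sets out from 3: C-prenylation with prenyl bromide in aqueous KOH should give the aromatic prenyl ketone F1, and the palladium-catalysed dearomative prenylation of step 3 should then give the diprenyl dienone F2. Mn(OAc)3/Cu(OAc)2 in AcOH should close rings B and C by two successive 5-exo radical cyclisations and end, by oxidative elimination, in the isopropenyl tricycle F3. Facial control in the second closure is weak in this variant, so the C3 epimer of F3 is removed by chromatography. Mukaiyama hydration (Co(acac)2, PhSiH3, O2, i-PrOH) of F3 comes back to the route at 11.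

Step 3. What may go wrong: attack at the butynyl-bearing ring carbon instead of the methyl-bearing one, O-allylation that does not revert, double allylation, or insufficient enantioselection. The fallback sets out from 5: uncatalysed alkylation with prenyl bromide and NaOMe in MeOH at 0 °C should give the racemic dienone F4 (regioisomers separated), which is resolved by preparative chromatography on a chiral stationary phase. The R enantiomer is 7, where the route is rejoined.

Step 2. What may go wrong: O-alkylation, and a second alkylation at the methyl-bearing carbon. The fallback sets out from 3: a Mannich reaction (aq. CH2O, Me2NH, EtOH) should give the Mannich base F5. Excess prop-1-yn-1-ylmagnesium bromide (THF/toluene, 80 °C) should then eliminate dimethylamine to an ortho-quinone methide and add to it in 1,4 fashion, which forms the same benzylic C–C bond and comes back to the route at 5.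

**Further compounds**
F1 | step 4 | 1-[2,4,6-trihydroxy-3-methyl-5-(3-methylbut-2-en-1-yl)phenyl]-2-methylpropan-1-one | CC(C)=CCc1c(O)c(C)c(O)c(C(=O)C(C)C)c1O
F2 | step 4 | (4R)-3,5-dihydroxy-4-methyl-4,6-bis(3-methylbut-2-en-1-yl)-2-(2-methylpropanoyl)cyclohexa-2,5-dien-1-one | CC(C)=CCC1=C(O)[C@@](C)(CC=C(C)C)C(O)=C(C(=O)C(C)C)C1=O
F3 | step 4 | (1S,3R,5S,7S)-8-hydroxy-4,4,7-trimethyl-9-(2-methylpropanoyl)-3-(prop-1-en-2-yl)tricyclo[5.3.1.0(1,5)]undec-8-ene-10,11-dione | CC(C)C(=O)C1=C(O)[C@]2(C)C[C@H]3C(C)(C)[C@@H](C(C)=C)C[C@@]3(C1=O)C2=O
F4 | step 3 | racemic 6-(but-2-yn-1-yl)-3,5-dihydroxy-4-methyl-4-(3-methylbut-2-en-1-yl)-2-(2-methylpropanoyl)cyclohexa-2,5-dien-1-one | CC#CCC1=C(O)C(C)(CC=C(C)C)C(O)=C(C(=O)C(C)C)C1=O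
F5 | step 2 | 1-{3-[(dimethylamino)methyl]-2,4,6-trihydroxy-5-methylphenyl}-2-methylpropan-1-one | CC(C)C(=O)c1c(O)c(C)c(O)c(CN(C)C)c1O
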